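**Retrosynthetic overview** (flavone numbering O1–C8a; piperidine N1', C2'–C6')
1. Ring D, the N‑methylpiperidine, has one stereocentre, C2'. It is bonded to C8 of ring A and sits between C8a–O1 and C7–OH. C2' is therefore set on an open chain, and ring D is closed far from it, at C4'–C5'.
2. Ring C is made last, by C–O cyclodehydration of a 1,3‑diketone obtained by benzoylating the ring A methyl ketone (Baker–Venkataraman logic). Ring B arrives with benzoyl chloride.
3. The acetyl group enters a 2‑substituted 5‑methoxyresorcinol whose two free positions are equivalent. This fixes the 5‑OMe/7‑OH/8‑piperidinyl pattern without a regiochemical choice.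
4. In ring D, N–CH3 comes from Boc (LiAlH4) and C4'=C5' from ring‑closing metathesis of an N‑Boc N‑allyl homoallylamine. C2' comes from allylmagnesium bromide and the (S)‑tert‑butanesulfinyl imine of 2,6‑dibenzyloxy‑4‑methoxybenzaldehyde.
5. Order of rings: A (bought), then D (step 7), then C (step 12).

Key step: step 7

Assumption: the allyl Grignard addition follows the magnesium‑chelated chair model usual for tert‑butanesulfinyl aldimines in CH2Cl2; should the flanking benzyloxy groups invert the sense, the (R)‑sulfinamide would be used in the same sequence.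

**Step 1**
Reactants: 1 2,4,6‑trimethoxybenzaldehyde
Product: 2 2,6‑dihydroxy‑4‑methoxybenzaldehyde
Conditions: AlCl3 (5 equiv), CH2Cl2, 0 °C to 40 °C; then ice‑cold 1 M HCl
Reagents that add atoms: none
Why: Chelation‑directed Lewis acid cleavage of aryl methyl ethers: AlCl3 held at the formyl oxygen activates only the two ortho methoxy groups for attack of chloride on methyl, the usual way from 2,6‑dimethoxybenzaldehydes to 2,6‑dihydroxybenzaldehydes, while the para methoxy group cannot chelate and should stay.

**Step 2**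
Reactants: 2 2,6‑dihydroxy‑4‑methoxybenzaldehyde; 3 benzyl bromide
Product: 4 2,6‑dibenzyloxy‑4‑methoxybenzaldehyde
Conditions: BnBr (2.5 equiv), K2CO3 (3 equiv), DMF, 60 °C
Reagents that add atoms: benzyl bromide (3), BrCc1ccccc1
Why: Williamson ether synthesis: both phenoxides, although hydrogen‑bonded to the aldehyde, are alkylated by the reactive benzylic bromide in warm DMF, and the aldehyde has no enolisable position to interfere.

**Step 3**
Reactants: 4 2,6‑dibenzyloxy‑4‑methoxybenzaldehyde; 5 (S)‑tert‑butanesulfinamide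
Product: 6 (S,E)‑N‑(2,6‑dibenzyloxy‑4‑methoxybenzylidene)‑2‑methylpropane‑2‑sulfinamide
Conditions: Ti(OEt)4 (2.5 equiv), THF, 70 °C; then brine, filtration
Reagents that add atoms: (S)‑tert‑butanesulfinamide (5), CC(C)(C)[S@](=O)N
Why: Titanium‑alkoxide‑mediated condensation of an aldehyde with tert‑butanesulfinamide: Ti(OEt)4 activates the hindered, electron‑rich formyl group and takes up the water, which should give only the (E)‑aldimine and leaves the sulfur stereocentre untouched.

**Step 4**
Reactants: 6 (S,E)‑sulfinyl imine; 7 allylmagnesium bromide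
Product: 8 (S)‑N‑[(R)‑1‑(2,6‑dibenzyloxy‑4‑methoxyphenyl)but‑3‑enyl]‑2‑methylpropane‑2‑sulfinamide
Conditions: CH2=CHCH2MgBr (1 M in Et2O, 2 equiv), CH2Cl2, −78 °C to −40 °C; then aq. NH4Cl
Reagents that add atoms: allylmagnesium bromide (7), C=CC[Mg]Br
Why: 1,2‑Addition of an allyl Grignard reagent to an N‑tert‑butanesulfinyl aldimine: in non‑coordinating CH2Cl2 magnesium is held by the sulfinyl oxygen in a six‑membered chair with tert‑butyl equatorial, which for the (S)‑sulfinyl (E)‑imine exposes the Re face of C=N and should set C2' as (R), and any minor diastereomer can be removed by chromatography at this stage.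

**Step 5**
Reactants: 8 (S,R)‑sulfinamide; 9 di‑tert‑butyl dicarbonate
Product: 11 tert‑butyl N‑[(R)‑1‑(2,6‑dibenzyloxy‑4‑methoxyphenyl)but‑3‑enyl]carbamate, via primary amine 10 (not isolated)
Conditions: HCl (4 M in dioxane, 2.5 equiv), MeOH, 0 °C, 30 min; concentrate; then Boc2O (1.2 equiv), NaHCO3, THF–H2O, rt
Reagents that add atoms: di‑tert‑butyl dicarbonate (9), CC(C)(C)OC(=O)OC(=O)OC(C)(C)C
Why: Acidic S–N cleavage of the sulfinamide followed by Boc protection of the liberated amine: methanolysis at sulfur is fast at 0 °C, well below the conditions under which the electron‑rich benzylic C2'–N bond could ionise, and neither operation touches a bond at C2'.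

**Step 6**
Reactants: 11 (R)‑homoallylic N‑Boc amine; 12 allyl bromide
Product: 13 tert‑butyl N‑allyl‑N‑[(R)‑1‑(2,6‑dibenzyloxy‑4‑methoxyphenyl)but‑3‑enyl]carbamate
Conditions: NaH (1.5 equiv), allyl bromide (2 equiv), DMF, 0 °C to rt
Reagents that add atoms: allyl bromide (12), C=CCBr
Why: SN2 N‑alkylation of a sodium carbamate: the deprotonated Boc‑NH group can take up only one allyl group, which avoids the over‑alkylation met with a free primary amine, and C2'–H is far too weakly acidic to be removed by NaH.

**Step 7**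
Reactants: 13 (R)‑N‑Boc N‑allyl homoallylamine
Product: 14 tert‑butyl (R)‑2‑(2,6‑dibenzyloxy‑4‑methoxyphenyl)‑3,6‑dihydro‑2H‑pyridine‑1‑carboxylate
Conditions: RuCl2(=CHPh)(PCy3)(H2IMes) (second‑generation Grubbs catalyst, 5 mol %), CH2Cl2 (0.01 M), 40 °C, argon
Reagents that add atoms: none
Why: Ring‑closing olefin metathesis: after loss of PCy3 the ruthenium benzylidene engages the less hindered N‑allyl terminus by [2+2] cycloaddition and cycloreversion, and the resulting alkylidene adds across the C‑allyl alkene to a ruthenacyclobutane whose cycloreversion forms C4'=C5' and passes on Ru=CH2, with ethene leaving the solution. The closest known reaction type is the closure of N‑acyl N‑allyl homoallylamines to 1,2,3,6‑tetrahydropyridines. Ring D is closed as a six‑membered ring from a 1,7‑diene with both terminal CH2 groups expelled, so the only new bond lies two atoms away from C2' and out of reach of the flanking benzyloxy groups. No stereocentre is created, and C2' has no bond made or broken and is homoallylic in both diene and product, so a single alkene shift cannot reach it. The step needs cyclisation over oligomerisation and freedom from alkene isomerisation. Dilution, the ease of six‑ring closure and the carbamate (which removes the nitrogen lone pair that would bind ruthenium and, by allylic strain against C2', turns both allyl arms to the same side) secure the first, and the mild temperature and short contact time secure the second.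

**Step 8**
Reactants: 14 (R)‑N‑Boc tetrahydropyridine
Product: 15 (R)‑2‑(2,6‑dibenzyloxy‑4‑methoxyphenyl)‑1‑methyl‑1,2,3,6‑tetrahydropyridine
Conditions: LiAlH4 (4 equiv), THF, 66 °C; then H2O
Reagents that add atoms: none
Why: Hydride reduction of a carbamate to an N‑methylamine: hydride addition expels tert‑butoxide, the formamide so formed is reduced through its iminium ion to N–CH3, and the aryl ethers, the isolated alkene and C2' are not affected.

**Step 9**
Reactants: 15 (R)‑N‑methyl tetrahydropyridine
Product: 16 (R)‑5‑methoxy‑2‑(1‑methylpiperidin‑2‑yl)benzene‑1,3‑diol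
Conditions: H2 (1 atm), Pd/C (palladium on carbon, 10 wt%), MeOH, rt
Reagents that add atoms: none
Why: Heterogeneous catalytic hydrogenation combined with O‑benzyl hydrogenolysis: the disubstituted C4'=C5' alkene is saturated first and both aryl benzyl ethers are then cleaved, while the ring C2'–N bond, buried between two ortho substituents, should resist hydrogenolysis in neutral methanol, and the sensitive diol is carried on at once.

**Step 10**
Reactants: 16 (R)‑aminoresorcinol; 17 acetic anhydride
Product: 18 1‑[2,4‑dihydroxy‑6‑methoxy‑3‑[(R)‑1‑methylpiperidin‑2‑yl]phenyl]ethanone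
Conditions: Ac2O (1.1 equiv), BF3·OEt2 (6 equiv), CH2Cl2, 0 °C to rt; then aq. NaHCO3
Reagents that add atoms: acetic anhydride (17), CC(=O)OC(C)=O
Why: Friedel–Crafts acylation of a resorcinol under BF3, fed by Fries‑type O‑to‑C acetyl transfer and known for amine‑bearing phloroglucinol ethers: the two open positions of ring A are equivalent so only one regioisomer can form, the amine is masked as its boron or ammonium adduct, and boron chelation between the new ketone and the neighbouring oxygen should stop a second acylation and spare the methoxy group.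

**Step 11**
Reactants: 18 (R)‑acetophenone; 19 benzoyl chloride
Product: 20 1‑[2,4‑dihydroxy‑6‑methoxy‑3‑[(R)‑1‑methylpiperidin‑2‑yl]phenyl]‑3‑phenylpropane‑1,3‑dione
Conditions: LiN(SiMe3)2 (5 equiv), THF, −78 °C to −10 °C; PhCOCl (1.05 equiv), −78 °C to rt; then 1 M HCl to pH 7
Reagents that add atoms: benzoyl chloride (19), O=C(Cl)c1ccccc1
Why: Claisen‑type C‑benzoylation of the lithium polyanion of an ortho‑hydroxyacetophenone, the direct variant of the Baker–Venkataraman route: the enolate carbon is the most nucleophilic site, any benzoate formed at a phenoxide is drained by acyl transfer to the same stabilised diketonate, and the cold basic medium offers no path for ionising C2'–N.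

**Step 12**
Reactants: 20 (R)‑1,3‑diketone
Product: 21 (R)‑7‑hydroxy‑5‑methoxy‑8‑(1‑methylpiperidin‑2‑yl)‑2‑phenyl‑4H‑chromen‑4‑one (CNP0152057.1)
Conditions: conc. HCl–AcOH (1:10), 50 °C; concentrate; then aq. NaHCO3 to pH 8
Reagents that add atoms: none
Why: Acid‑catalysed cyclodehydration, the closing step of the Baker–Venkataraman flavone synthesis: only the phenol ortho to the acyl chain can add to the benzoyl carbonyl, and loss of water from the six‑membered hemiketal gives ring C with the piperidine at C8, the free hydroxyl at C7 and the methoxy group at C5, while the acyl‑substituted ring A is a much poorer donor so C2' should hold its configuration at this temperature.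

**Compound list**
1 | 2,4,6‑trimethoxybenzaldehyde | COc1cc(OC)c(C=O)c(OC)c1 | starting material
2 | 2,6‑dihydroxy‑4‑methoxybenzaldehyde | COc1cc(O)c(C=O)c(O)c1 | intermediate
3 | benzyl bromide | BrCc1ccccc1 | starting material
4 | 2,6‑dibenzyloxy‑4‑methoxybenzaldehyde | COc1cc(OCc2ccccc2)c(C=O)c(OCc2ccccc2)c1 | intermediate
5 | (S)‑tert‑butanesulfinamide | CC(C)(C)[S@](=O)N | starting material
6 | (S,E)‑N‑(2,6‑dibenzyloxy‑4‑methoxybenzylidene)‑2‑methylpropane‑2‑sulfinamide | CC(C)(C)[S@](=O)/N=C/c1c(OCc2ccccc2)cc(OC)cc1OCc1ccccc1 | intermediate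
7 | allylmagnesium bromide | C=CC[Mg]Br | starting material
8 | (S)‑N‑[(R)‑1‑(2,6‑dibenzyloxy‑4‑methoxyphenyl)but‑3‑enyl]‑2‑methylpropane‑2‑sulfinamide | CC(C)(C)[S@](=O)N[C@H](CC=C)c1c(OCc2ccccc2)cc(OC)cc1OCc1ccccc1 | intermediate
9 | di‑tert‑butyl dicarbonate | CC(C)(C)OC(=O)OC(=O)OC(C)(C)C | starting material
10 | (R)‑1‑(2,6‑dibenzyloxy‑4‑methoxyphenyl)but‑3‑en‑1‑amine (formed as its hydrochloride, freed in the flask) | N[C@H](CC=C)c1c(OCc2ccccc2)cc(OC)cc1OCc1ccccc1 | intermediate
11 | tert‑butyl N‑[(R)‑1‑(2,6‑dibenzyloxy‑4‑methoxyphenyl)but‑3‑enyl]carbamate | CC(C)(C)OC(=O)N[C@H](CC=C)c1c(OCc2ccccc2)cc(OC)cc1OCc1ccccc1 | intermediate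
12 | allyl bromide | C=CCBr | starting material
13 | tert‑butyl N‑allyl‑N‑[(R)‑1‑(2,6‑dibenzyloxy‑4‑methoxyphenyl)but‑3‑enyl]carbamate | COc1cc(OCc2ccccc2)c([C@@H](CC=C)N(CC=C)C(=O)OC(C)(C)C)c(OCc2ccccc2)c1 | intermediate
14 | tert‑butyl (R)‑2‑(2,6‑dibenzyloxy‑4‑methoxyphenyl)‑3,6‑dihydro‑2H‑pyridine‑1‑carboxylate | COc1cc(OCc2ccccc2)c([C@H]2CC=CCN2C(=O)OC(C)(C)C)c(OCc2ccccc2)c1 | intermediate
15 | (R)‑2‑(2,6‑dibenzyloxy‑4‑methoxyphenyl)‑1‑methyl‑1,2,3,6‑tetrahydropyridine | COc1cc(OCc2ccccc2)c([C@H]2CC=CCN2C)c(OCc2ccccc2)c1 | intermediate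
16 | (R)‑5‑methoxy‑2‑(1‑methylpiperidin‑2‑yl)benzene‑1,3‑diol | COc1cc(O)c([C@H]2CCCCN2C)c(O)c1 | intermediate
17 | acetic anhydride | CC(=O)OC(C)=O | starting material
18 | 1‑[2,4‑dihydroxy‑6‑methoxy‑3‑[(R)‑1‑methylpiperidin‑2‑yl]phenyl]ethanone | COc1cc(O)c([C@H]2CCCCN2C)c(O)c1C(C)=O | intermediate
19 | benzoyl chloride | O=C(Cl)c1ccccc1 | starting material
20 | 1‑[2,4‑dihydroxy‑6‑methoxy‑3‑[(R)‑1‑methylpiperidin‑2‑yl]phenyl]‑3‑phenylpropane‑1,3‑dione | COc1cc(O)c([C@H]2CCCCN2C)c(O)c1C(=O)CC(=O)c1ccccc1 | intermediate
21 | (R)‑7‑hydroxy‑5‑methoxy‑8‑(1‑methylpiperidin‑2‑yl)‑2‑phenyl‑4H‑chromen‑4‑one | COc1cc(O)c([C@H]2CCCCN2C)c2oc(-c3ccccc3)cc(=O)c12 | target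

**Total step count:** 12. **Longest linear sequence:** 12 steps (1 to 21).

**Steps most likely to fail**

**Step 10 (C‑acetylation).**
- What may go wrong: in the Lewis acidic medium the benzylic C2'–N bond of the very electron‑rich ring may ionise reversibly. Alternatively, ring A may be protonated at its piperidine‑bearing carbon, with loss and return of the cyclic iminium ion. Either process erodes the configuration at C2'. At the low temperature needed to suppress this, the O‑to‑C acetyl transfer may stall.
- Fallback (sets out from 15, comes back at 18): the acetyl group is brought in by organolithium chemistry while both phenols are still benzylated. The trifluoroacetate salt of 15 is brominated with N‑bromosuccinimide in MeCN at −20 °C at one of the two equivalent ring A positions, giving (R)‑2‑(3‑bromo‑2,6‑dibenzyloxy‑4‑methoxyphenyl)‑1‑methyl‑1,2,3,6‑tetrahydropyridine F1. Bromine–lithium exchange with n‑BuLi in THF at −78 °C and trapping with N‑methoxy‑N‑methylacetamide gives 1‑[2,4‑dibenzyloxy‑6‑methoxy‑3‑[(R)‑1‑methyl‑1,2,3,6‑tetrahydropyridin‑2‑yl]phenyl]ethanone F2. Hydrogenation over Pd/C in MeOH then saturates C4'=C5' and removes both benzyl groups. This reaches 18 without the free aminoresorcinol meeting an acid.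

**Step 11 (C‑benzoylation of the polyanion).**
- What may go wrong: enolisation of a poorly soluble trilithio species may be incomplete, benzoylation at oxygen may not be drained to carbon, or a second benzoylation may occur at the diketone carbon.
- Fallback (sets out from 18, comes back at 20): the classical two‑stage Baker–Venkataraman sequence, in which the acyl group is first parked on oxygen and then delivered intramolecularly. Benzoyl chloride (3 equiv) in pyridine with 4‑dimethylaminopyridine gives 4‑acetyl‑5‑methoxy‑2‑[(R)‑1‑methylpiperidin‑2‑yl]‑1,3‑phenylene dibenzoate F3. KOt‑Bu in THF at 0 °C enolises the ketone and moves the neighbouring benzoyl group from oxygen to carbon, giving 3‑hydroxy‑5‑methoxy‑2‑[(R)‑1‑methylpiperidin‑2‑yl]‑4‑(3‑oxo‑3‑phenylpropanoyl)phenyl benzoate F4. K2CO3 in MeOH at rt removes the remaining benzoate and returns to 20.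

**Step 7 (ring‑closing metathesis).**
- What may go wrong: ring closure may be slow if the two benzyloxy groups lock the carbamate in a rotamer that keeps the allyl arms apart. Intermolecular metathesis and ruthenium hydride alkene migration along the allyl arms could then compete.
- Fallback (sets out from 11, comes back at 16): ring D is closed at N1'–C6' by cyclohydrocarbonylation, with C6' coming from CO. Linear‑selective hydroformylation of 11 uses Rh(acac)(CO)2 and BIPHEPHOS under CO/H2 (1:1, 4 atm) in THF at 65 °C and gives tert‑butyl N‑[(R)‑1‑(2,6‑dibenzyloxy‑4‑methoxyphenyl)‑5‑oxopentyl]carbamate F5. In the same pot, with a trace of pyridinium p‑toluenesulfonate, F5 closes on the carbamate N–H and loses water, giving tert‑butyl (R)‑2‑(2,6‑dibenzyloxy‑4‑methoxyphenyl)‑3,4‑dihydro‑2H‑pyridine‑1‑carboxylate F6. Hydrogenation over Pd/C in MeOH saturates C5'=C6' and removes both benzyl groups, giving tert‑butyl (R)‑2‑(2,6‑dihydroxy‑4‑methoxyphenyl)piperidine‑1‑carboxylate F7. Excess LiAlH4 in THF at 66 °C converts Boc into N–CH3 and returns to 16.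

**Further compounds**
F1 | step 10 | (R)‑2‑(3‑bromo‑2,6‑dibenzyloxy‑4‑methoxyphenyl)‑1‑methyl‑1,2,3,6‑tetrahydropyridine | COc1cc(OCc2ccccc2)c([C@H]2CC=CCN2C)c(OCc2ccccc2)c1Br
F2 | step 10 | 1‑[2,4‑dibenzyloxy‑6‑methoxy‑3‑[(R)‑1‑methyl‑1,2,3,6‑tetrahydropyridin‑2‑yl]phenyl]ethanone | COc1cc(OCc2ccccc2)c([C@H]2CC=CCN2C)c(OCc2ccccc2)c1C(C)=O
F3 | step 11 | 4‑acetyl‑5‑methoxy‑2‑[(R)‑1‑methylpiperidin‑2‑yl]‑1,3‑phenylene dibenzoate | COc1cc(OC(=O)c2ccccc2)c([C@H]2CCCCN2C)c(OC(=O)c2ccccc2)c1C(C)=O
F4 | step 11 | 3‑hydroxy‑5‑methoxy‑2‑[(R)‑1‑methylpiperidin‑2‑yl]‑4‑(3‑oxo‑3‑phenylpropanoyl)phenyl benzoate | COc1cc(OC(=O)c2ccccc2)c([C@H]2CCCCN2C)c(O)c1C(=O)CC(=O)c1ccccc1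
F5 | step 7 | tert‑butyl N‑[(R)‑1‑(2,6‑dibenzyloxy‑4‑methoxyphenyl)‑5‑oxopentyl]carbamate | CC(C)(C)OC(=O)N[C@H](CCCC=O)c1c(OCc2ccccc2)cc(OC)cc1OCc1ccccc1
F6 | step 7 | tert‑butyl (R)‑2‑(2,6‑dibenzyloxy‑4‑methoxyphenyl)‑3,4‑dihydro‑2H‑pyridine‑1‑carboxylate | COc1cc(OCc2ccccc2)c([C@H]2CCC=CN2C(=O)OC(C)(C)C)c(OCc2ccccc2)c1
F7 | step 7 | tert‑butyl (R)‑2‑(2,6‑dihydroxy‑4‑methoxyphenyl)piperidine‑1‑carboxylate | COc1cc(O)c([C@H]2CCCCN2C(=O)OC(C)(C)C)c(O)c1
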